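Numbering (2-oxaspiro[4.5]decane): C1 lactone carbinol, O2, C3 lactone C=O, C4 CH2, C5 spiro, C6 ketone, C7=C8, C9 CH–OAc, C10 CH2. Retrosynthesis cuts the C9 acetate, then C9–H (back to an ene-1,4-dione, the desilylated form of a 9-silyloxy-7,9-dien-6-one), then the C5–C1 bond, then the acylal C1–O bond that joins chain and arylacetate.
Enabling feature: C5–C10 with C6=O and C9–O para to each other, together with C4H2–C3(=O), are homogentisic acid. C5 is therefore the substituted ortho carbon of a phenol, and C1 (allylic, already carrying the lactone oxygen and a leaving acetate) is the terminus of a 1-acyloxy-π-allyl palladium complex.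
Forward, chain joining: geranyl acetate gives the (2E,5E)-7-silyloxy enal (epoxidation, selenide opening, selenoxide elimination); homogentisic lactone gives a caesium hydroxy-arylacetate; the two are joined as a mixed acylal with acetyl chloride.
Ring order: the carbocycle is present as the arene from the start; the γ-lactone is the only ring made, closed onto C5 with dearomatisation in the Pd step; desilylation, 1,2-reduction and acetylation follow.
Stereochemistry: 2E comes from geranyl acetate and 5E from a selenoxide syn-elimination; C1 and C5 are set in the Pd step (chiral bisphosphine for the allyl face, five-ring transition state for the arene face); C9 by substrate-controlled hydride delivery.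

Key step: step 9

Assumption: which antipode of the DACH-phenyl bisphosphine gives (1R) in step 9 has to be settled by experiment; homogentisic acid γ-lactone is taken as purchasable, otherwise it is one acid-catalysed dehydration from homogentisic acid.

Step 1
Reactants: 1 geranyl acetate
Product: 2 (2E)-6,7-epoxy-3,7-dimethyloct-2-en-1-yl acetate (racemic at C6)
Conditions: mCPBA, NaHCO3, CH2Cl2, 0 °C
Reagents that add atoms: mCPBA (3-chloroperoxybenzoic acid), OOC(=O)c1cccc(Cl)c1
Why: Prilezhaev epoxidation should take place only at the electron-rich 6,7-alkene, the 2,3-alkene being deactivated by the allylic acetate; the epoxide stereocentre is formed racemic and is erased in step 2.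

Step 2
Reactants: 2 (2E)-6,7-epoxy-3,7-dimethyloct-2-en-1-yl acetate
Product: 4 (2E,5E)-7-hydroxy-3,7-dimethylocta-2,5-dien-1-yl acetate, via hydroxy selenide 3 (not isolated)
Conditions: (PhSe)2, NaBH4, EtOH, rt; then 30% H2O2, THF, 0 °C → rt
Reagents that add atoms: none
Why: Selenide opening of the epoxide at the less substituted C6 (SN2) followed by selenoxide syn-elimination, which can only proceed towards C5 because C7 carries no hydrogen, should give the E-disubstituted alkene and the tertiary allylic alcohol (epoxide to allylic alcohol transposition).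

Step 3
Reactants: 4 (2E,5E)-7-hydroxy-3,7-dimethylocta-2,5-dien-1-yl acetate
Product: 5 (2E,5E)-7-[(tert-butyldimethylsilyl)oxy]-3,7-dimethylocta-2,5-dien-1-yl acetate
Conditions: TBSOTf, 2,6-lutidine, CH2Cl2, −78 → 0 °C
Reagents that add atoms: tert-butyldimethylsilyl triflate, CC(C)(C)[Si](C)(C)OS(=O)(=O)C(F)(F)F
Why: Silylation of a tertiary alcohol with a silyl triflate and a hindered base is standard; the bulky tertiary TBS ether is chosen because it has to survive the Lewis-acidic acyl chloride of step 8.

Step 4
Reactants: 5 (2E,5E)-7-[(tert-butyldimethylsilyl)oxy]-3,7-dimethylocta-2,5-dien-1-yl acetate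
Product: 6 (2E,5E)-7-[(tert-butyldimethylsilyl)oxy]-3,7-dimethylocta-2,5-dien-1-ol
Conditions: K2CO3 (cat.), MeOH, 0 °C → rt
Reagents that add atoms: none
Why: Base-catalysed methanolysis (transesterification) removes the primary acetate while the hindered tertiary silyl ether is inert.

Step 5
Reactants: 6 (2E,5E)-7-[(tert-butyldimethylsilyl)oxy]-3,7-dimethylocta-2,5-dien-1-ol
Product: 7 (2E,5E)-7-[(tert-butyldimethylsilyl)oxy]-3,7-dimethylocta-2,5-dienal
Conditions: activated MnO2, CH2Cl2, rt
Reagents that add atoms: none
Why: Manganese dioxide oxidation of a primary allylic alcohol is neutral and heterogeneous, so the 2E geometry should be kept and the skipped diene should not move into conjugation.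

Step 6
Reactants: 8 homogentisic acid γ-lactone
Product: 9 5-[(tert-butyldimethylsilyl)oxy]benzofuran-2(3H)-one
Conditions: TBSCl, imidazole, CH2Cl2, 0 °C → rt
Reagents that add atoms: tert-butyldimethylsilyl chloride, CC(C)(C)[Si](C)(C)Cl
Why: Silylation of the only free phenol with a silyl chloride and imidazole; the lactone keeps the other phenol oxygen and the carboxyl group masked, and this silyl group later becomes the dienol ether.

Step 7
Reactants: 9 5-[(tert-butyldimethylsilyl)oxy]benzofuran-2(3H)-one
Product: 10 caesium {5-[(tert-butyldimethylsilyl)oxy]-2-hydroxyphenyl}acetate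
Conditions: CsOH·H2O (1.0 equiv), THF/H2O, 0 °C; freeze-dry
Reagents that add atoms: caesium hydroxide, [Cs+].[OH-]
Why: Saponification of the strained aryl lactone with exactly one equivalent of hydroxide should be much faster than attack on the aryl silyl ether and gives the phenol–carboxylate mono-salt directly, avoiding the free acid, which relactonises.

Step 8
Reactants: 7 (2E,5E)-7-[(tert-butyldimethylsilyl)oxy]-3,7-dimethylocta-2,5-dienal, 11 acetyl chloride, 10 caesium {5-[(tert-butyldimethylsilyl)oxy]-2-hydroxyphenyl}acetate
Product: 13 (2E,5E)-1-acetoxy-7-[(tert-butyldimethylsilyl)oxy]-3,7-dimethylocta-2,5-dien-1-yl {5-[(tert-butyldimethylsilyl)oxy]-2-hydroxyphenyl}acetate (both epimers at C1), via 1-chloroallyl acetate 12 (not isolated)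
Conditions: 7 (1.1 equiv), 11 (1.0 equiv), ZnCl2 (2 mol%), CH2Cl2, −30 °C; evaporate cold; then 10, DMF, −30 → 0 °C
Reagents that add atoms: none
Why: Zinc chloride-catalysed 1,2-addition of the acyl chloride to the aldehyde (α-chloroalkyl ester formation) should give the kinetic 1-chloroallyl acetate at low temperature, and the caesium carboxylate then displaces chloride at the acetoxy-bearing CH terminus (acyloxyalkylation of a carboxylate, the phenol staying protonated); the acylal stereocentre is left uncontrolled because it is ionised in step 9.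

Step 9
Reactants: 13 (2E,5E)-1-acetoxy-7-[(tert-butyldimethylsilyl)oxy]-3,7-dimethylocta-2,5-dien-1-yl {5-[(tert-butyldimethylsilyl)oxy]-2-hydroxyphenyl}acetate
Product: 14 (1R,5S)-9-[(tert-butyldimethylsilyl)oxy]-1-[(1E,4E)-6-[(tert-butyldimethylsilyl)oxy]-2,6-dimethylhepta-1,4-dien-1-yl]-2-oxaspiro[4.5]deca-7,9-diene-3,6-dione
Conditions: Pd2(dba)3·CHCl3 (2.5 mol%), DACH-phenyl bisphosphine [N,N'-trans-cyclohexane-1,2-diylbis(2-diphenylphosphinobenzamide)] (7.5 mol%, the enantiomer that delivers (1R)-14), Bu4NCl (20 mol%), CH2Cl2 (0.02 M), 0 °C → rt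
Reagents that add atoms: none
Why: Proposed new method: Pd(0) ionises the acetate of 13 with inversion to a 1-acyloxy-π-allyl complex held to the arylacetate through the ester, and the phenol, deprotonated by the departing acetate, attacks the oxygen-bearing allyl terminus anti to palladium through its substituted ortho carbon, which forms C5–C1, closes the γ-lactone and leaves a 2,4-dienone that cannot rearomatise and is kept as the silyl dienol ether; the closest known reaction types are the Pd-catalysed intramolecular ipso-allylation of phenols to spirocyclohexadienones and the Pd-catalysed asymmetric substitution of allylic gem-diacetates and of γ-acyloxybutenolides at the acyloxy-bearing carbon. The lactone closes in a 5-exo mode with the allyl C=C left exocyclic, the only accessible ring size, since O-attack, attack at the distal allyl carbon or attack by the unsubstituted ortho carbon would all need seven-membered rings. C1 is controlled by the chiral bisphosphine: each acylal epimer ionises and closes with overall retention, so the two diastereomeric π-allyl complexes must interconvert faster than ring closure, which reversible acetate return and the chloride additive (through the configurationally labile 1-chloroallyl ester) are meant to ensure, the chiral pocket then selecting the allyl face that closes. C5 is controlled by the arene face that fits the compact five-membered transition state, in which the phenolate oxygen is expected to stay on the side of the palladium-bound alkenyl chain (ion pairing, hydrogen bond to a ligand N–H), so that the alkenyl group ends syn to the ring ketone. The step needs C- over O-alkylation, ring closure before the phenol can reclose onto the ester carbonyl, and retention of the 2E alkene; these rest on the tether geometry, on base-free conditions and on fast intramolecular capture before syn–anti exchange at the disubstituted allyl terminus.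

Step 10
Reactants: 14 (1R,5S)-9-[(tert-butyldimethylsilyl)oxy]-1-[(1E,4E)-6-[(tert-butyldimethylsilyl)oxy]-2,6-dimethylhepta-1,4-dien-1-yl]-2-oxaspiro[4.5]deca-7,9-diene-3,6-dione
Product: 15 (1R,5R)-1-[(1E,4E)-6-hydroxy-2,6-dimethylhepta-1,4-dien-1-yl]-2-oxaspiro[4.5]dec-7-ene-3,6,9-trione
Conditions: 48% aq. HF, MeCN, 0 °C → rt
Reagents that add atoms: none
Why: Acidic fluoride desilylation should cleave the silyl dienol ether, whose enol ketonises by protonation at C10 to the ene-1,4-dione (the quaternary C5 blocks aromatisation), and should also free the tertiary alcohol, while neither stereocentre is enolisable.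

Step 11
Reactants: 15 (1R,5R)-1-[(1E,4E)-6-hydroxy-2,6-dimethylhepta-1,4-dien-1-yl]-2-oxaspiro[4.5]dec-7-ene-3,6,9-trione
Product: 16 (1R,5R,9S)-9-hydroxy-1-[(1E,4E)-6-hydroxy-2,6-dimethylhepta-1,4-dien-1-yl]-2-oxaspiro[4.5]dec-7-ene-3,6-dione
Conditions: NaBH4 (1.0 equiv), CeCl3·7H2O, MeOH, −78 °C
Reagents that add atoms: none
Why: Luche 1,2-reduction should select the C9 carbonyl, since C6 is shielded by the adjacent quaternary C5, and hydride is expected to arrive from the face opposite the C1 arm of the spirolactone (pseudo-axial, shielding its own face), which sets the 9-hydroxyl cis to C1.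

Step 12
Reactants: 16 (1R,5R,9S)-9-hydroxy-1-[(1E,4E)-6-hydroxy-2,6-dimethylhepta-1,4-dien-1-yl]-2-oxaspiro[4.5]dec-7-ene-3,6-dione
Product: 17 (+)-miliusane XVII
Conditions: Ac2O, pyridine, DMAP (cat.), CH2Cl2, 0 °C
Reagents that add atoms: acetic anhydride, CC(=O)OC(C)=O
Why: Nucleophile-catalysed acylation acetylates the secondary allylic alcohol and leaves the tertiary alcohol untouched for steric reasons.

Compound list
1 | geranyl acetate [(2E)-3,7-dimethylocta-2,6-dien-1-yl acetate] | CC(=O)OC/C=C(\C)CCC=C(C)C | starting material
2 | (2E)-6,7-epoxy-3,7-dimethyloct-2-en-1-yl acetate (racemic at C6) | CC(=O)OC/C=C(\C)CCC1OC1(C)C | intermediate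
3 | (2E)-7-hydroxy-3,7-dimethyl-6-(phenylselanyl)oct-2-en-1-yl acetate (racemic, formed in the flask) | CC(=O)OC/C=C(\C)CCC([Se]c1ccccc1)C(C)(C)O | intermediate
4 | (2E,5E)-7-hydroxy-3,7-dimethylocta-2,5-dien-1-yl acetate | CC(=O)OC/C=C(\C)C/C=C/C(C)(C)O | intermediate
5 | (2E,5E)-7-[(tert-butyldimethylsilyl)oxy]-3,7-dimethylocta-2,5-dien-1-yl acetate | CC(=O)OC/C=C(\C)C/C=C/C(C)(C)O[Si](C)(C)C(C)(C)C | intermediate
6 | (2E,5E)-7-[(tert-butyldimethylsilyl)oxy]-3,7-dimethylocta-2,5-dien-1-ol | OC/C=C(\C)C/C=C/C(C)(C)O[Si](C)(C)C(C)(C)C | intermediate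
7 | (2E,5E)-7-[(tert-butyldimethylsilyl)oxy]-3,7-dimethylocta-2,5-dienal | O=C/C=C(\C)C/C=C/C(C)(C)O[Si](C)(C)C(C)(C)C | intermediate
8 | homogentisic acid γ-lactone [5-hydroxybenzofuran-2(3H)-one] | O=C1Cc2cc(O)ccc2O1 | starting material
9 | 5-[(tert-butyldimethylsilyl)oxy]benzofuran-2(3H)-one | O=C1Cc2cc(O[Si](C)(C)C(C)(C)C)ccc2O1 | intermediate
10 | caesium {5-[(tert-butyldimethylsilyl)oxy]-2-hydroxyphenyl}acetate | [Cs+].[O-]C(=O)Cc1cc(O[Si](C)(C)C(C)(C)C)ccc1O | intermediate
11 | acetyl chloride | CC(Cl)=O | starting material
12 | (2E,5E)-1-chloro-7-[(tert-butyldimethylsilyl)oxy]-3,7-dimethylocta-2,5-dien-1-yl acetate (racemic at C1, formed in the flask) | CC(=O)OC(Cl)/C=C(\C)C/C=C/C(C)(C)O[Si](C)(C)C(C)(C)C | intermediate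
13 | (2E,5E)-1-acetoxy-7-[(tert-butyldimethylsilyl)oxy]-3,7-dimethylocta-2,5-dien-1-yl {5-[(tert-butyldimethylsilyl)oxy]-2-hydroxyphenyl}acetate (both epimers at C1) | CC(=O)OC(OC(=O)Cc1cc(O[Si](C)(C)C(C)(C)C)ccc1O)/C=C(\C)C/C=C/C(C)(C)O[Si](C)(C)C(C)(C)C | intermediate
14 | (1R,5S)-9-[(tert-butyldimethylsilyl)oxy]-1-[(1E,4E)-6-[(tert-butyldimethylsilyl)oxy]-2,6-dimethylhepta-1,4-dien-1-yl]-2-oxaspiro[4.5]deca-7,9-diene-3,6-dione (5S only by CIP priority change; same spatial arrangement as 5R in 15–17) | CC(C)(C)[Si](C)(C)OC1=C[C@]2(CC(=O)O[C@@H]2/C=C(\C)C/C=C/C(C)(C)O[Si](C)(C)C(C)(C)C)C(=O)C=C1 | intermediate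
15 | (1R,5R)-1-[(1E,4E)-6-hydroxy-2,6-dimethylhepta-1,4-dien-1-yl]-2-oxaspiro[4.5]dec-7-ene-3,6,9-trione | O=C1C=CC(=O)[C@@]2(CC(=O)O[C@@H]2/C=C(\C)C/C=C/C(C)(C)O)C1 | intermediate
16 | (1R,5R,9S)-9-hydroxy-1-[(1E,4E)-6-hydroxy-2,6-dimethylhepta-1,4-dien-1-yl]-2-oxaspiro[4.5]dec-7-ene-3,6-dione | O[C@@H]1C=CC(=O)[C@@]2(CC(=O)O[C@@H]2/C=C(\C)C/C=C/C(C)(C)O)C1 | intermediate
17 | (+)-miliusane XVII [(1R,5R,9S)-1-[(1E,4E)-6-hydroxy-2,6-dimethylhepta-1,4-dien-1-yl]-3,6-dioxo-2-oxaspiro[4.5]dec-7-en-9-yl acetate] | CC(=O)O[C@@H]1C=CC(=O)[C@@]2(CC(=O)O[C@@H]2/C=C(\C)C/C=C/C(C)(C)O)C1 | target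

Total step count: 12. Longest linear sequence: 10 steps (steps 1–5, then 8–12).

Steps most likely to fail

Step 9. Several processes may defeat it. The two acylal epimers may not equilibrate at the π-allyl stage, so that the catalyst only resolves them and C1 forms with low enantiopurity. The arene-face selectivity at C5 may be poor. The phenol may reclose onto the ester carbonyl and expel the enal. The allyl complex may lose a proton from the doubly allylic CH2. The product may re-ionise at its allylic lactone C–O bond. The fallback uses known enolate chemistry, sets out from enal 7 and returns at ene-dione 15; the spiro centre is built from a ketone enolate instead of a phenol. 1,4-Dioxaspiro[4.5]dec-6-en-8-one F1 (from commercial 1,4-cyclohexanedione mono-ethylene ketal by IBX dehydrogenation) would be alkylated at its α'-carbon through the kinetic lithium enolate (LDA, THF, −78 °C, methyl bromoacetate) to methyl (8-oxo-1,4-dioxaspiro[4.5]dec-6-en-9-yl)acetate F2. A second deprotonation at the same carbon is unambiguous because the other α-position is vinylic. Aldol addition of that enolate to 7 would form the C5–C1 bond, and the aldolate would close onto the methyl ester to give the spirolactone ketal (1R,5R)-9,9-ethylenedioxy-1-[(1E,4E)-6-[(tert-butyldimethylsilyl)oxy]-2,6-dimethylhepta-1,4-dien-1-yl]-2-oxaspiro[4.5]dec-7-ene-3,6-dione F3 as a racemic mixture of diastereomers. The required isomer would be isolated by chromatography and chiral-phase HPLC. Aqueous HF in MeCN would then remove the ketal and the silyl ether to give 15.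

Step 8. The allylic chloride may transpose to the tertiary position or lose HCl to dienyl acetates, the carboxylate may attack the distal allyl carbon, the tertiary silyl ether may be cleaved by the zinc chloride/acetyl chloride pair, and the product may relactonise if the medium turns basic. The fallback avoids the allylic halide, sets out from enal 7 (with salt 10) and returns at 14. The enal would be converted with acetic anhydride and a catalytic mild Lewis acid into the geminal diacetate (2E,5E)-7-[(tert-butyldimethylsilyl)oxy]-3,7-dimethylocta-2,5-diene-1,1-diyl diacetate F4. F4 would be combined with 10 under the catalyst of step 9, so that carboxylate exchange at the acetoxy-bearing allyl terminus generates 13 in the flask and the ring closure follows in the same operation.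

Step 11. Hydride delivery may be unselective between the two faces of C9, or conjugate reduction of the ene-dione may compete. The fallback changes from substrate-controlled reduction to inversion, sets out from 15 and returns at 17. If the reduction gives mainly the 9-epimer (1R,5R,9R)-9-hydroxy-1-[(1E,4E)-6-hydroxy-2,6-dimethylhepta-1,4-dien-1-yl]-2-oxaspiro[4.5]dec-7-ene-3,6-dione F5, a Mitsunobu reaction with acetic acid (PPh3, DIAD, AcOH, THF, 0 °C) would invert C9 and install the acetate in one operation, leaving the tertiary alcohol untouched.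

Further compounds
F1 | step 9 | 1,4-dioxaspiro[4.5]dec-6-en-8-one | O=C1C=CC2(CC1)OCCO2
F2 | step 9 | methyl (8-oxo-1,4-dioxaspiro[4.5]dec-6-en-9-yl)acetate (racemic) | COC(=O)CC1CC2(OCCO2)C=CC1=O
F3 | step 9 | (1R,5R)-9,9-ethylenedioxy-1-[(1E,4E)-6-[(tert-butyldimethylsilyl)oxy]-2,6-dimethylhepta-1,4-dien-1-yl]-2-oxaspiro[4.5]dec-7-ene-3,6-dione | C1COC2(O1)C[C@]3(CC(=O)O[C@@H]3/C=C(\C)C/C=C/C(C)(C)O[Si](C)(C)C(C)(C)C)C(=O)C=C2
F4 | step 8 | (2E,5E)-7-[(tert-butyldimethylsilyl)oxy]-3,7-dimethylocta-2,5-diene-1,1-diyl diacetate | CC(=O)OC(OC(C)=O)/C=C(\C)C/C=C/C(C)(C)O[Si](C)(C)C(C)(C)C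
F5 | step 11 | (1R,5R,9R)-9-hydroxy-1-[(1E,4E)-6-hydroxy-2,6-dimethylhepta-1,4-dien-1-yl]-2-oxaspiro[4.5]dec-7-ene-3,6-dione | O[C@H]1C=CC(=O)[C@@]2(CC(=O)O[C@@H]2/C=C(\C)C/C=C/C(C)(C)O)C1
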